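The numbers in the tables are calculated with made-up constants.

Monday's flask has about 1.96 mM of reagent left over at 15.0 min, counting one reagent per target. Yet between 6.00 min and that reading it makes target at 0.273 mM min⁻¹, while Saturday's flask, charged with 24 mM, makes it at 0.271 mM min⁻¹. Over these readings the rate is zero order in reagent, so what I watch is the catalyst.

| flask | starting material | reagent | free catalyst | remark | time |
|---|---|---|---|---|---|
| Sunday's | 20 mM | 12 mM | 0.56 mM | run made earlier |  |
| Monday's | 20 mM | 6 mM | 0.56 mM | run made earlier |  |
| Saturday's | 20 mM | 24 mM | 0.56 mM | run made earlier |  |
| spring | 20 mM | 12.0 mM | 0.56 mM | one stirred flow tank at steady state, fed with the mixture as stated, mean residence time 20 min |  |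
| dusk | 20 mM | 12.0 mM (fed, over 16.0 min) | 0.56 mM | a stirred flask in which reagent is dosed at a steady rate over 16.0 min without added volume, worked up at 20 min | 20 min |
| midnight | 20 mM | 12.0 mM | 0.56 mM | a closed flask charged with all of it at once and left for 20 min | 20 min |
| noon | 20 mM | 12.0 mM | 0.56 mM | a tube with plug flow, the mixed feed as stated, residence time 20 min | 20 min |

- Sunday's (time / min: target / %): 3.00: 3.1; 6.00: 7.1; 10.0: 14.0; 12.0: 15.5; 15.0: 20.7; 20.0: 25.4
- Monday's (time / min: target / %): 1.33: 2.1; 2.00: 1.6; 4.00: 5.2; 6.00: 7.9; 10.0: 13.2; 15.0: 20.2
- Saturday's (time / min: target / %): 1.33: 1.0; 2.00: 2.9; 4.00: 4.9; 6.00: 7.3; 10.0: 14.5; 15.0: 19.5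

(each reading ± 0.5 percentage points)

- the stated concentrations are those of everything mixed, before any reaction; amounts are the same in each set-up
- candidate steps: reagent + free catalyst -> catalyst intermediate A; catalyst intermediate A -> by-product + catalyst intermediate B; catalyst intermediate D -> free catalyst + target; starting material + catalyst intermediate C <-> catalyst intermediate D; catalyst intermediate B <-> catalyst intermediate C; target + by-product -> side product
- the feed brings no volume worth counting
- the earlier runs were made in a closed, stirred flask

1. the set-up with the highest amount of target at the outlet or at the end, in percent of the starting material put in ("none" if the first two lie within 2 percentage points) (spring / dusk / midnight / noon / none)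
2. amount of target at the outlet or at the end, in percent of the starting material put in, spring
3. amount of target at the outlet or at the end, in percent of the starting material put in, dusk
4. amount of target at the outlet or at the end, in percent of the starting material put in, midnight
5. amount of target at the outlet or at the end, in percent of the starting material put in, noon

Midnight has Sunday's charge, and each slice of noon's tube sees the same history, so I have two ways to their figure. The first is Sunday's last reading, 25.4 %. The second takes the mean of Monday's and Saturday's last readings and runs on at their frozen rate, which gives 26.7 %. They part by 1.3 percentage points, against a scatter of 0.5 points per reading. Sunday's curve shows which one cheats: it makes 0.311 mM min⁻¹ up to 10.0 min and then 0.228 mM min⁻¹, so the frozen line runs high and I keep the reading.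

The number I carry is the round rate (turnover frequency), the target made per amount of free catalyst charged per minute, averaged from the start: 0.454 min⁻¹ on Sunday's reading. The spring tank works at its outlet state all the time, so I give it Sunday's late rate, which is a round rate of 0.407 min⁻¹ and a yield of 22.8 %. Dusk's dose of 0.750 mM min⁻¹ outruns the early rate, so I put dusk a little under midnight, and I expect no winner.

The forecast says spring 26.5 %, dusk 25 %, midnight 25.8 %, noon 25.8 %, best none, on the ground that the curves overlap, “so the rate is zero order in reagent”. For spring it stands above my figure.

The flasks give spring 22.8 %, dusk 24.8 %, midnight 25.6 %, noon 25.6 %, best none, and the forecast is right on each within the tolerance.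

    reagent + free catalyst → catalyst intermediate A (k = 21000 L mol⁻¹ min⁻¹)
    catalyst intermediate A → by-product + catalyst intermediate B (k = 2.40 min⁻¹)
    catalyst intermediate D → free catalyst + target (k = 24.0 min⁻¹)
    starting material + catalyst intermediate C ⇌ catalyst intermediate D (K = 79.0 L mol⁻¹, k = 39.0 L mol⁻¹ min⁻¹)
    catalyst intermediate B ⇌ catalyst intermediate C (K = 15.0, k = 26.0 min⁻¹)
    target + by-product → side product (k = 0.310 L mol⁻¹ min⁻¹)

In midnight, reagent passes onto free catalyst with a half-life of 0.059 min at the charge, and starting material still stands at 74.0 % at the end. Catalyst intermediate A has a half-life of 0.29 min by its step. Catalyst intermediate C has 0.89 min, by its forward step alone, as charged. Catalyst intermediate D has 1.7 s. Catalyst intermediate B has 1.6 s, by its forward step alone, and these last two pass on quicker than the first two. The round rate comes to 0.457 min⁻¹ at midnight and 0.408 min⁻¹ in spring. Midnight's figure leaves the forecast's 25.8 % in a run that strays in free catalyst or in time: at 0.689 mM of free catalyst it has moved 5 points, where the round rate reckons 5.9 points. With all amounts held, it has moved 5 points at 15.7 min and at 24.6 min.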